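**Strategy.** The target is disconnected at the C1–C6 bond shared by the oxirane and the cyclohexenone ring (7-oxabicyclo[4.1.0]hept-3-en-2-one numbering; C1: quaternary, farnesyl-bearing, α to the C2 ketone; C6: epoxide CH). A reductive intramolecular Darzens reaction forms it: SmI2 converts the achiral CCl2 group of an acyclic (Z)-dichloro enone aldehyde into a chloro enolate that adds to the aldehyde, closing the carbocycle, and the aldolate then expels chloride, closing the oxirane. The step exploits the C2 ketone, the epoxide oxygen (former aldehyde oxygen) and the C5-OH/C4-CH2OH 1,3-diol, tied as an acetonide that holds C5–O pseudoequatorial and so directs both new stereocentres. The hydroxymethylglutarate half-ester is attached last.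

Key step: step 6

Remark on the chemistry: compound 12 is expected to exist as the cyclic hemiketal of the ring-opened hydroxy ketone, and pig liver esterase is taken to deliver the (S)-half ester 20.

Step 1
Reactants: 1 (2E,6E)-farnesyl bromide; 2 dichloromethane
Product: 4 (3E,7E)-1,1-dichloro-4,8,12-trimethyltrideca-3,7,11-triene, via dichloromethyllithium 3 (not isolated)
Conditions: 2, LDA, THF, −100 °C; then 1, DMPU, −100 → −78 °C
Reagents that add atoms: none
Why: Dichloromethyllithium is alkylated by the primary allylic bromide in an SN2 reaction (carbenoid alkylation) faster than it decomposes at −100 °C, and the fully substituted γ-carbon disfavours SN2′ attack, so the E,E-triene is carried through unchanged.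

Step 2
Reactants: 5 2,2-dimethyl-1,3-dioxan-5-one; 6 formaldehyde (37% aqueous)
Product: 7 (S)-4-(hydroxymethyl)-2,2-dimethyl-1,3-dioxan-5-one
Conditions: L-proline (30 mol%), DMSO, 23 °C
Reagents that add atoms: none
Why: Proline-catalysed direct aldol reaction (α-hydroxymethylation) in which the enamine of the symmetric ketone adds to formaldehyde through the carboxylic-acid-bridged transition state, which should set C4 as S.

Step 3
Reactants: 7 (S)-4-(hydroxymethyl)-2,2-dimethyl-1,3-dioxan-5-one; 8 (triphenylphosphoranylidene)ketene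
Product: 10 (8aR)-2,2-dimethyl-8,8a-dihydro-4H-pyrano[3,4-d][1,3]dioxin-6-one, via ester ylide 9 (not isolated)
Conditions: toluene, 80 °C
Reagents that add atoms: none
Why: The primary hydroxyl adds to the ketene unit to give ester ylide 9, whose intramolecular Wittig reaction with the activated α,α'-dioxygenated ketone closes the unsaturated δ-lactone (acylation–Wittig lactonisation cascade), so that the ring itself fixes the carbonyl cis to the stereocentre under base-free conditions.

Step 4
Reactants: 4 (3E,7E)-1,1-dichloro-4,8,12-trimethyltrideca-3,7,11-triene; 10 (8aR)-2,2-dimethyl-8,8a-dihydro-4H-pyrano[3,4-d][1,3]dioxin-6-one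
Product: 12 (8aR)-6-[(3E,7E)-1,1-dichloro-4,8,12-trimethyltrideca-3,7,11-trien-1-yl]-2,2-dimethyl-8,8a-dihydro-4H-pyrano[3,4-d][1,3]dioxin-6-ol (cyclic hemiketal; both C6 epimers), via dichloroalkyllithium 11 (not isolated)
Conditions: 4 (1.3 equiv), LDA (1.2 equiv), THF–Et2O, −100 °C; then 10, −100 → −78 °C; AcOH quench at −78 °C
Reagents that add atoms: none
Why: α-Lithiation of the gem-dichloride gives carbenoid 11, which adds 1,2 to the lactone carbonyl (acylation of a lithium carbenoid), the β,β-disubstituted alkene blocking conjugate addition and the chlorine-stabilised tetrahedral alkoxide preventing a second addition.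

Step 5
Reactants: 12 cyclic hemiketal
Product: 14 (4R,5Z)-5-[(5E,9E)-3,3-dichloro-6,10,14-trimethyl-2-oxopentadeca-5,9,13-trien-1-ylidene]-2,2-dimethyl-1,3-dioxane-4-carbaldehyde, via open-chain hydroxy ketone 13 (not isolated)
Conditions: Dess–Martin periodinane, pyridine, CH2Cl2, 0 → 23 °C; used crude
Reagents that add atoms: none
Why: Dess–Martin oxidation drains the fast ring–chain equilibrium through hydroxy ketone 13, whose primary alcohol is the only oxidisable group, under buffered conditions that should leave the α-oxygenated stereocentre intact.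

Step 6
Reactants: 14 (Z)-dichloro enone aldehyde
Product: 17 acetonide of (1R,5R,6R)-5-hydroxy-4-(hydroxymethyl)-1-[(2E,6E)-3,7,11-trimethyldodeca-2,6,10-trien-1-yl]-7-oxabicyclo[4.1.0]hept-3-en-2-one (dioxane across C4-CH2O and C5-O; epoxide oxygen cis to C5–O), via samarium chloro-enolate 15 (not isolated), via samarium chlorohydrin aldolate 16 (not isolated)
Conditions: SmI2 (2.05 equiv, 0.1 M in THF, added dropwise), THF, −78 °C; then 23 °C
Reagents that add atoms: none
Why: Two equivalents of SmI2 reductively cleave one C–Cl bond of the α,α-dichloro ketone to give the trivalent-samarium chloro-enolate 15 (alkyl chain syn to O–Sm, chlorine syn to the vinyl group), which adds to the tethered aldehyde to give aldolate 16, whose samarium alkoxide then displaces the remaining tertiary α-keto chloride with inversion to form the oxirane. The closest known reaction type is the SmI2-mediated Reformatsky-type aldol of gem-dihalo carbonyl compounds followed by Darzens-type halohydrin closure, here run intramolecularly. The cyclohexenone closes by a 6-(enolendo)-exo-trig aldol addition that makes the C1–C6 bond (target numbering), and the oxirane by a 3-exo-tet substitution at C1. C6 is set by the acetonide, which holds the C5–O bond pseudoequatorial and anti to the forming bond (Felkin–Anh arrangement) while the samarium bridge between enolate and aldehyde oxygens places the new alkoxide axial and therefore cis to C5–O; C1 is set by the stereoelectronic demand that only a chlorine axial and anti to this alkoxide can be displaced, so the achiral CCl2 carbon becomes the quaternary centre with the epoxide oxygen cis to C5–O. The step needs chemoselective reduction of the C–Cl bond before ketyl formation at the aldehyde or enone and a stop after the first chlorine, which the much faster electron transfer to α-halo ketones at −78 °C and the slow addition of just two equivalents should secure. As no base is present, the acidic C5–H (α to the aldehyde and γ to the enone) should not epimerise, and aldolates that cannot close can revert by retro-aldol reaction.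

Step 7
Reactants: 17 epoxy enone acetonide
Product: 18 (1R,5R,6R)-5-hydroxy-4-(hydroxymethyl)-1-[(2E,6E)-3,7,11-trimethyldodeca-2,6,10-trien-1-yl]-7-oxabicyclo[4.1.0]hept-3-en-2-one
Conditions: AcOH–H2O–THF (3:1:1), 35 °C
Reagents that add atoms: none
Why: Acid-catalysed acetal hydrolysis, in which the oxirane flanked by a ketone and an oxygenated carbon resists acid-catalysed opening, so that mild aqueous acetic acid should free the 1,3-diol without touching the epoxide or the triene.

Step 8
Reactants: 19 dimethyl 3-hydroxy-3-methylpentanedioate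
Product: 20 (S)-3-hydroxy-5-methoxy-3-methyl-5-oxopentanoic acid
Conditions: pig liver esterase, pH 7 phosphate buffer, 1 M NaOH (pH-stat), 25 °C; then HCl to pH 2
Reagents that add atoms: water (O)
Why: Enzymatic desymmetrisation of the prochiral diester, in which the esterase hydrolyses one enantiotopic ester group and thereby creates the tertiary carbinol stereocentre as S.

Step 9
Reactants: 20 (S)-half ester
Product: 21 1-methyl 5-[2-(trimethylsilyl)ethyl] (R)-3-hydroxy-3-methylpentanedioate
Conditions: 2-(trimethylsilyl)ethanol, DCC, DMAP (cat.), CH2Cl2, 0 → 23 °C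
Reagents that add atoms: 2-(trimethylsilyl)ethanol (C[Si](C)(C)CCO)
Why: Steglich esterification of the free acid arm, the tertiary alcohol being too hindered to be acylated and the stereocentre untouched (the descriptor becomes R only because the priorities of the two arms change).

Step 10
Reactants: 21 mixed diester
Product: 22 (R)-3-hydroxy-3-methyl-5-oxo-5-[2-(trimethylsilyl)ethoxy]pentanoic acid
Conditions: LiI, EtOAc, reflux; then 0.5 M HCl
Reagents that add atoms: none
Why: SN2 dealkylation by iodide, which attacks the methyl group far faster than the primary 2-silylethyl group and works under neutral conditions that avoid retro-aldol cleavage of the β-hydroxy ester.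

Step 11
Reactants: 18 epoxy enone diol; 22 (R)-half acid
Product: 23 1-{[(1R,5R,6R)-5-hydroxy-2-oxo-1-[(2E,6E)-3,7,11-trimethyldodeca-2,6,10-trien-1-yl]-7-oxabicyclo[4.1.0]hept-3-en-4-yl]methyl} 5-[2-(trimethylsilyl)ethyl] (R)-3-hydroxy-3-methylpentanedioate
Conditions: PPh3, DIAD, THF, 0 °C
Reagents that add atoms: none
Why: Mitsunobu esterification, in which the primary allylic alcohol is activated as its alkoxyphosphonium salt and displaced by the carboxylate whereas the hindered secondary alcohol between the oxirane and the substituted alkene and the tertiary alcohol of 22 should not react.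

Step 12
Reactants: 23 silylethyl ester
Product: 24 (3S)-3-hydroxy-5-{[(1R,5R,6R)-5-hydroxy-2-oxo-1-[(2E,6E)-3,7,11-trimethyldodeca-2,6,10-trien-1-yl]-7-oxabicyclo[4.1.0]hept-3-en-4-yl]methoxy}-3-methyl-5-oxopentanoic acid
Conditions: tris(dimethylamino)sulfonium difluorotrimethylsilicate (TASF), DMF, 0 °C; then dilute HCl to pH 3
Reagents that add atoms: none
Why: Fluoride-induced β-elimination of the 2-(trimethylsilyl)ethyl ester under nearly neutral conditions should release the acid (now the lower-priority arm, hence S) without cleaving the allylic ester or opening the oxirane, whose cis hydroxyl cannot attack it from the rear.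

**Compound list**

1 | (2E,6E)-farnesyl bromide | CC(C)=CCC/C(C)=C/CC/C(C)=C/CBr | starting material
2 | dichloromethane | ClCCl | starting material
3 | dichloromethyllithium | [Li]C(Cl)Cl | intermediate
4 | (3E,7E)-1,1-dichloro-4,8,12-trimethyltrideca-3,7,11-triene | CC(C)=CCC/C(C)=C/CC/C(C)=C/CC(Cl)Cl | intermediate
5 | 2,2-dimethyl-1,3-dioxan-5-one | CC1(C)OCC(=O)CO1 | starting material
6 | formaldehyde | C=O | starting material
7 | (S)-4-(hydroxymethyl)-2,2-dimethyl-1,3-dioxan-5-one | CC1(C)OCC(=O)[C@H](CO)O1 | intermediate
8 | (triphenylphosphoranylidene)ketene | O=C=C=P(c1ccccc1)(c1ccccc1)c1ccccc1 | starting material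
9 | ester ylide, [(4S)-2,2-dimethyl-5-oxo-1,3-dioxan-4-yl]methyl (triphenylphosphoranylidene)acetate | CC1(C)OCC(=O)[C@H](COC(=O)C=P(c2ccccc2)(c2ccccc2)c2ccccc2)O1 | intermediate
10 | (8aR)-2,2-dimethyl-8,8a-dihydro-4H-pyrano[3,4-d][1,3]dioxin-6-one (acetonide-fused 5,6-dihydro-2H-pyran-2-one, C=C from the ring-fusion carbon) | O=C1C=C2COC(C)(C)O[C@H]2CO1 | intermediate
11 | (3E,7E)-1,1-dichloro-4,8,12-trimethyltrideca-3,7,11-trien-1-yllithium | CC(C)=CCC/C(C)=C/CC/C(C)=C/CC([Li])(Cl)Cl | intermediate
12 | cyclic hemiketal, (8aR)-6-[(3E,7E)-1,1-dichloro-4,8,12-trimethyltrideca-3,7,11-trien-1-yl]-2,2-dimethyl-8,8a-dihydro-4H-pyrano[3,4-d][1,3]dioxin-6-ol (both C6 epimers) | CC(C)=CCC/C(C)=C/CC/C(C)=C/CC(Cl)(Cl)C1(O)C=C2COC(C)(C)O[C@H]2CO1 | intermediate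
13 | (1Z,5E,9E)-3,3-dichloro-1-[(4R)-4-(hydroxymethyl)-2,2-dimethyl-1,3-dioxan-5-ylidene]-6,10,14-trimethylpentadeca-5,9,13-trien-2-one | CC(C)=CCC/C(C)=C/CC/C(C)=C/CC(Cl)(Cl)C(=O)/C=C1/COC(C)(C)O[C@H]1CO | intermediate
14 | (4R,5Z)-5-[(5E,9E)-3,3-dichloro-6,10,14-trimethyl-2-oxopentadeca-5,9,13-trien-1-ylidene]-2,2-dimethyl-1,3-dioxane-4-carbaldehyde | CC(C)=CCC/C(C)=C/CC/C(C)=C/CC(Cl)(Cl)C(=O)/C=C1/COC(C)(C)O[C@H]1C=O | intermediate
15 | samarium chloro-enolate of 14 (diiodosamarium enolate, alkyl chain syn to O–Sm) | CC(C)=CCC/C(C)=C/CC/C(C)=C/C/C(Cl)=C(\O[Sm](I)I)/C=C1/COC(C)(C)O[C@H]1C=O | intermediate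
16 | samarium chlorohydrin aldolate (cyclised; chlorine at C1 trans to the C6 alkoxide, alkoxide cis to C5–O) | CC(C)=CCC/C(C)=C/CC/C(C)=C/C[C@]1(Cl)[C@H](O[Sm](I)I)[C@@H]3OC(C)(C)OCC3=CC1=O | intermediate
17 | acetonide of 18 (2,2-dimethyl-1,3-dioxane fused across C4-CH2O and C5-O of the (1R,5R,6R)-1-farnesyl-7-oxabicyclo[4.1.0]hept-3-en-2-one; epoxide oxygen cis to C5–O) | CC(C)=CCC/C(C)=C/CC/C(C)=C/C[C@@]12O[C@@H]1[C@@H]3OC(C)(C)OCC3=CC2=O | intermediate
18 | (1R,5R,6R)-5-hydroxy-4-(hydroxymethyl)-1-[(2E,6E)-3,7,11-trimethyldodeca-2,6,10-trien-1-yl]-7-oxabicyclo[4.1.0]hept-3-en-2-one | CC(C)=CCC/C(C)=C/CC/C(C)=C/C[C@@]12O[C@@H]1[C@H](O)C(CO)=CC2=O | intermediate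
19 | dimethyl 3-hydroxy-3-methylpentanedioate | COC(=O)CC(C)(O)CC(=O)OC | starting material
20 | (S)-3-hydroxy-5-methoxy-3-methyl-5-oxopentanoic acid | COC(=O)C[C@@](C)(O)CC(=O)O | intermediate
21 | 1-methyl 5-[2-(trimethylsilyl)ethyl] (R)-3-hydroxy-3-methylpentanedioate | COC(=O)C[C@@](C)(O)CC(=O)OCC[Si](C)(C)C | intermediate
22 | (R)-3-hydroxy-3-methyl-5-oxo-5-[2-(trimethylsilyl)ethoxy]pentanoic acid | OC(=O)C[C@@](C)(O)CC(=O)OCC[Si](C)(C)C | intermediate
23 | 2-(trimethylsilyl)ethyl ester of the target (R at the glutarate carbinol carbon by priority change) | CC(C)=CCC/C(C)=C/CC/C(C)=C/C[C@@]12O[C@@H]1[C@H](O)C(COC(=O)C[C@@](C)(O)CC(=O)OCC[Si](C)(C)C)=CC2=O | intermediate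
24 | (3S)-3-hydroxy-5-{[(1R,5R,6R)-5-hydroxy-2-oxo-1-[(2E,6E)-3,7,11-trimethyldodeca-2,6,10-trien-1-yl]-7-oxabicyclo[4.1.0]hept-3-en-4-yl]methoxy}-3-methyl-5-oxopentanoic acid (CNP0134663.2) | CC(C)=CCC/C(C)=C/CC/C(C)=C/C[C@@]12O[C@@H]1[C@H](O)C(COC(=O)C[C@@](C)(O)CC(=O)O)=CC2=O | target

**Step count.** Total: 12 steps. Longest linear sequence: 8 steps (5 → 7 → 10 → 12 → 14 → 17 → 18 → 23 → 24; steps 2, 3, 4, 5, 6, 7, 11, 12).

**Steps most likely to fail**

Step 6. The chlorohydrin aldolate may be reduced a second time before it closes, the aldehyde may undergo ketyl (pinacol) chemistry, or the samarium-bound alkoxide may displace the tertiary chloride too slowly. The fallback separates bond formation from ring closure. Starting from 14, a chromium Reformatsky reaction (CrCl2, LiI cat., THF, 0 °C) should give a non-basic, non-reducing chromium aldolate that is worked up to the isolated trans-chlorohydrin F1. F1 is then closed in a separate operation with K2CO3 in MeOH at 0 °C, which returns to the route at 17.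

Step 5. The oxidation may stall because the primary alcohol stays locked in the cyclic hemiketal, or the hemiketal may ionise and dehydrate under the reagent. The fallback avoids any free hydroxy ketone. Starting from lactone 10, Me(MeO)NH·HCl with i-PrMgCl (THF, −20 °C) opens the ring to the (Z)-hydroxy Weinreb amide F2. F2 is silylated at once (Et3SiCl, imidazole) to the triethylsilyl ether F3. Carbenoid 11, generated as in step 4, adds to F3 to give the dichloro ketone silyl ether F4, which cannot form a hemiketal. Swern oxidation (oxalyl chloride, DMSO, then i-Pr2NEt, −78 → −30 °C) converts the primary silyl ether directly into the aldehyde, which returns to the route at 14.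

Step 2. Conversion may be low, a second hydroxymethylation may compete, and enantiomeric purity may erode through retro-aldol reaction or enolisation of the α-oxygenated ketone. The fallback uses auxiliary control. Starting from 5, condensation with (S)-1-amino-2-(methoxymethyl)pyrrolidine gives the SAMP hydrazone F5. Deprotonation (t-BuLi, THF, −78 °C) and alkylation with benzyl chloromethyl ether at −100 °C give the alkylated hydrazone F6. Aqueous oxalic acid cleaves the auxiliary to give the benzyl ether F7, and hydrogenolysis (H2, Pd/C, EtOAc) returns to the route at 7.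

**Further compounds**

F1 | step 6 | trans-chlorohydrin (free alcohol corresponding to 16; chlorine at C1 trans to C6-OH, C6-OH cis to C5–O) | CC(C)=CCC/C(C)=C/CC/C(C)=C/C[C@]1(Cl)[C@H](O)[C@@H]3OC(C)(C)OCC3=CC1=O
F2 | step 5 | (2Z)-2-[(4R)-4-(hydroxymethyl)-2,2-dimethyl-1,3-dioxan-5-ylidene]-N-methoxy-N-methylacetamide | CON(C)C(=O)/C=C1/COC(C)(C)O[C@H]1CO
F3 | step 5 | triethylsilyl ether of F2 | CON(C)C(=O)/C=C1/COC(C)(C)O[C@H]1CO[Si](CC)(CC)CC
F4 | step 5 | triethylsilyl ether of open-chain hydroxy ketone 13 | CC(C)=CCC/C(C)=C/CC/C(C)=C/CC(Cl)(Cl)C(=O)/C=C1/COC(C)(C)O[C@H]1CO[Si](CC)(CC)CC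
F5 | step 2 | SAMP hydrazone of 2,2-dimethyl-1,3-dioxan-5-one | CC1(C)OCC(=NN2CCC[C@H]2COC)CO1
F6 | step 2 | SAMP hydrazone of (S)-4-[(benzyloxy)methyl]-2,2-dimethyl-1,3-dioxan-5-one | CC1(C)OCC(=NN2CCC[C@H]2COC)[C@H](COCc3ccccc3)O1
F7 | step 2 | (S)-4-[(benzyloxy)methyl]-2,2-dimethyl-1,3-dioxan-5-one | CC1(C)OCC(=O)[C@H](COCc2ccccc2)O1
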